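**Retrosynthetic overview**
- Last: hydrolytic opening of an enol lactone that comes from ligand-controlled, para-selective dearomative prenylation (Pd) at the lavandulyl-bearing carbon of a pyranocoumarin phenol; this sets the quaternary centre.
- Lavandulyl group: Negishi coupling of the aryl bromide with (S)-lavandulylzinc iodide (from an Evans dienolate prenylation); benzylic centre: Rh-catalysed asymmetric 1,4-addition of phenylboronic acid to the coumarin C=C.
- Key C–C bond (chromanone C4–C3): the NHC-derived Breslow intermediate of the ring aldehyde, an acyl anion equivalent, displaces a secondary bromide with inversion and closes the cis-2,3-dimethyl dihydropyranone.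
- Bromo ether aldehyde: from 5,7-dihydroxycoumarin by 7-O opening of (2S,3S)-2,3-dimethyloxirane, ortho-formylation and Appel inversion.
- Ring order: aromatic ring and lactone ring bought as the coumarin, then the dihydropyranone ring (key step), then dearomatisation of the carbocycle, then the lactone ring is opened.

Assumption: the target is drawn as one tautomer of an enolised cyclic β-triketone, and 5,7-dihydroxycoumarin, (2S,3S)-2,3-dimethyloxirane and 3-methylbut-2-en-1-yl acetate are taken as catalogue chemicals.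

**Route**

Step 1
Reactants: 1 (4S)-4-benzyl-1,3-oxazolidin-2-one; 2 3-methylbut-2-enoyl chloride
Product: 3 (4S)-4-benzyl-3-(3-methylbut-2-enoyl)-1,3-oxazolidin-2-one
Conditions: n-BuLi, THF, −78 °C; then 2, −78 → 0 °C
Reagents that add atoms: none
Why: N-acylation of the lithiated Evans oxazolidinone with an acid chloride is a standard imide formation that installs the auxiliary needed to control the lavandulyl stereocentre.

Step 2
Reactants: 3 (4S)-4-benzyl-3-(3-methylbut-2-enoyl)-1,3-oxazolidin-2-one; 4 1-bromo-3-methylbut-2-ene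
Product: 5 (4S)-4-benzyl-3-[(2S)-5-methyl-2-(prop-1-en-2-yl)hex-4-enoyl]-1,3-oxazolidin-2-one
Conditions: NaN(SiMe3)2, THF, −78 °C; then 4, −78 → −40 °C
Reagents that add atoms: none
Why: Evans asymmetric alkylation in its deconjugative form, in which γ-deprotonation gives the chelated Z-dienolate that is prenylated at the α-carbon on the face opposite the benzyl group, setting the 2S centre and moving the alkene into the isopropenyl position.

Step 3
Reactants: 5 (4S)-4-benzyl-3-[(2S)-5-methyl-2-(prop-1-en-2-yl)hex-4-enoyl]-1,3-oxazolidin-2-one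
Product: 6 (2S)-5-methyl-2-(prop-1-en-2-yl)hex-4-en-1-ol
Conditions: LiBH4, H2O (1 equiv), Et2O, 0 °C
Reagents that add atoms: none
Why: reductive cleavage of the imide with LiBH4 gives the primary alcohol without touching the β,γ-alkene or the new stereocentre and returns the auxiliary.

Step 4
Reactants: 6 (2S)-5-methyl-2-(prop-1-en-2-yl)hex-4-en-1-ol
Product: 7 (3S)-3-(iodomethyl)-2,6-dimethylhepta-1,5-diene
Conditions: PPh3, I2, imidazole, CH2Cl2, 0 °C
Reagents that add atoms: iodine, II
Why: Appel iodination acts only at the primary CH2 group, so the adjacent stereocentre is untouched.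

Step 5
Reactants: 8 5,7-dihydroxy-2H-chromen-2-one; 9 (2S,3S)-2,3-dimethyloxirane
Product: 10 5-hydroxy-7-{[(2R,3S)-3-hydroxybutan-2-yl]oxy}-2H-chromen-2-one
Conditions: Cs2CO3 (0.2 equiv), DMF, 85 °C, sealed tube
Reagents that add atoms: none
Why: base-catalysed SN2 opening of the C2-symmetric epoxide by the more acidic 7-OH (the vinylogous-acid phenol of the coumarin) inverts the attacked carbon to give the 2R aryl ether, while the carbinol carbon keeps its S configuration.

Step 6
Reactants: 10 5-hydroxy-7-{[(2R,3S)-3-hydroxybutan-2-yl]oxy}-2H-chromen-2-one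
Product: 11 5-hydroxy-7-{[(2R,3S)-3-hydroxybutan-2-yl]oxy}-2-oxo-2H-chromene-6-carbaldehyde
Conditions: MgCl2, Et3N, (CH2O)n, MeCN, reflux; then 1 M HCl
Reagents that add atoms: paraformaldehyde (formaldehyde unit), C=O
Why: the MgCl2/Et3N ortho-formylation of phenols (Casnati–Skattebøl reaction) delivers the formyl group only ortho to the free 5-OH, and C6 is the single open ortho position.

Step 7
Reactants: 11 5-hydroxy-7-{[(2R,3S)-3-hydroxybutan-2-yl]oxy}-2-oxo-2H-chromene-6-carbaldehyde
Product: 12 7-{[(2R,3R)-3-bromobutan-2-yl]oxy}-5-hydroxy-2-oxo-2H-chromene-6-carbaldehyde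
Conditions: PPh3, Br2, imidazole, CH2Cl2, 0 °C → rt
Reagents that add atoms: bromine, BrBr
Why: Appel-type bromination with Ph3PBr2 displaces the activated secondary alcohol with inversion, turning the 3S carbinol into the 3R bromide while the aryloxy-bearing carbon is untouched.

Step 8
Reactants: 12 7-{[(2R,3R)-3-bromobutan-2-yl]oxy}-5-hydroxy-2-oxo-2H-chromene-6-carbaldehyde
Product: 13 (7S,8R)-5-hydroxy-7,8-dimethyl-7,8-dihydro-2H,6H-pyrano[3,2-g]chromene-2,6-dione
Conditions: 3-benzyl-5-(2-hydroxyethyl)-4-methylthiazol-3-ium chloride (20 mol%), K2CO3 (1.5 equiv), THF, 65 °C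
Reagents that add atoms: none
Why: Proposed new method: the thiazolylidene adds to the aldehyde to form a Breslow intermediate, an acyl anion equivalent whose nucleophilic carbon displaces the secondary bromide in a 6-exo-tet SN2 closure, so the carbonyl carbon and the bromide-bearing carbon (both electrophilic in normal polarity) are joined with inversion (3R bromide to 7S) to give the cis-2,3-dimethyl dihydropyranone directly, the closest known reaction being the NHC-catalysed intramolecular nucleophilic substitution of 2-(2-haloethoxy)benzaldehydes to chroman-4-ones, so far shown for primary leaving groups.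

Step 9
Reactants: 13 (7S,8R)-5-hydroxy-7,8-dimethyl-7,8-dihydro-2H,6H-pyrano[3,2-g]chromene-2,6-dione; 14 phenylboronic acid
Product: 15 (4R,7S,8R)-5-hydroxy-7,8-dimethyl-4-phenyl-3,4,7,8-tetrahydro-2H,6H-pyrano[3,2-g]chromene-2,6-dione
Conditions: Rh(acac)(C2H4)2 (3 mol%), (R)-SEGPHOS [(R)-5,5'-bis(diphenylphosphino)-4,4'-bi-1,3-benzodioxole], 14 (5 equiv), 1,4-dioxane/H2O 10:1, 60 °C
Reagents that add atoms: none
Why: Hayashi–Miyaura rhodium-catalysed asymmetric 1,4-addition of an arylboronic acid to a coumarin, in which the (R)-SEGPHOS complex selects the alkene face and sets the 4R benzylic centre as in the known tolterodine lactone synthesis.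

Step 10
Reactants: 15 (4R,7S,8R)-5-hydroxy-7,8-dimethyl-4-phenyl-3,4,7,8-tetrahydro-2H,6H-pyrano[3,2-g]chromene-2,6-dione
Product: 16 (4R,7S,8R)-10-bromo-5-hydroxy-7,8-dimethyl-4-phenyl-3,4,7,8-tetrahydro-2H,6H-pyrano[3,2-g]chromene-2,6-dione
Conditions: NBS, MeCN, 0 °C, dark
Reagents that add atoms: N-bromosuccinimide, O=C1CCC(=O)N1Br
Why: electrophilic aromatic bromination occurs at C10, the only free position of the trioxygenated ring and para to the free phenol.

Step 11
Reactants: 16 (4R,7S,8R)-10-bromo-5-hydroxy-7,8-dimethyl-4-phenyl-3,4,7,8-tetrahydro-2H,6H-pyrano[3,2-g]chromene-2,6-dione; 7 (3S)-3-(iodomethyl)-2,6-dimethylhepta-1,5-diene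
Product: 18 (4R,7S,8R)-5-hydroxy-7,8-dimethyl-10-[(2R)-5-methyl-2-(prop-1-en-2-yl)hex-4-en-1-yl]-4-phenyl-3,4,7,8-tetrahydro-2H,6H-pyrano[3,2-g]chromene-2,6-dione, via lavandulylzinc iodide 17 (not isolated)
Conditions: 7, Zn dust, LiCl, THF, 40 °C; then 16, Pd(OAc)2 (4 mol%), SPhos [2-dicyclohexylphosphino-2',6'-dimethoxybiphenyl] (8 mol%), THF, 25 → 50 °C
Reagents that add atoms: none
Why: Negishi sp2–sp3 cross-coupling with Pd(OAc)2/SPhos tolerates the free phenol, ketone and lactone, and the lavandulyl stereocentre is kept because it lies β to zinc and takes no part in the coupling.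

Step 12
Reactants: 18 (4R,7S,8R)-5-hydroxy-7,8-dimethyl-10-[(2R)-5-methyl-2-(prop-1-en-2-yl)hex-4-en-1-yl]-4-phenyl-3,4,7,8-tetrahydro-2H,6H-pyrano[3,2-g]chromene-2,6-dione; 19 3-methylbut-2-en-1-yl acetate
Product: 21 (3R)-3-{(2R,3S,8S)-5-hydroxy-2,3-dimethyl-8-(3-methylbut-2-en-1-yl)-8-[(2R)-5-methyl-2-(prop-1-en-2-yl)hex-4-en-1-yl]-4,7-dioxo-3,4,7,8-tetrahydro-2H-chromen-6-yl}-3-phenylpropanoic acid, via dearomatised enol lactone 20 (not isolated)
Conditions: Pd2(dba)3 (2.5 mol%), DACH-phenyl Trost ligand [trans-N,N'-bis(2-diphenylphosphinobenzoyl)cyclohexane-1,2-diamine] (7.5 mol%) of the handedness that delivers (10S)-20, Cs2CO3 (1.1 equiv), 19, THF, 0 °C → rt; then LiOH, THF/H2O, 0 °C; then 1 M HCl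
Reagents that add atoms: lithium hydroxide, [Li+].[OH-]
Why: Proposed new method: the phenoxide attacks the π-prenyl palladium complex through its para carbon C10, the site flanked by two oxygen-bearing carbons, with the chiral ligand intended to select the ring face that gives 10S (its mirror-image ligand would give the C10 epimer), and the resulting enol lactone, an activated acyl donor, is then hydrolysed to the acid and the enolised triketone, the closest known reactions being the para-selective Tsuji–Trost dearomative allylation of 3,5-dialkoxyphenols and palladium-catalysed asymmetric allylic dearomatisation of phenols and naphthols.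

**Compound list**

1 | (4S)-4-benzyl-1,3-oxazolidin-2-one | O=C1N[C@@H](Cc2ccccc2)CO1 | starting material
2 | 3-methylbut-2-enoyl chloride | CC(C)=CC(Cl)=O | starting material
3 | (4S)-4-benzyl-3-(3-methylbut-2-enoyl)-1,3-oxazolidin-2-one | CC(C)=CC(=O)N1C(=O)OC[C@@H]1Cc1ccccc1 | intermediate
4 | 1-bromo-3-methylbut-2-ene | CC(C)=CCBr | starting material
5 | (4S)-4-benzyl-3-[(2S)-5-methyl-2-(prop-1-en-2-yl)hex-4-enoyl]-1,3-oxazolidin-2-one | C=C(C)[C@H](CC=C(C)C)C(=O)N1C(=O)OC[C@@H]1Cc1ccccc1 | intermediate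
6 | (2S)-5-methyl-2-(prop-1-en-2-yl)hex-4-en-1-ol | C=C(C)[C@H](CC=C(C)C)CO | intermediate
7 | (3S)-3-(iodomethyl)-2,6-dimethylhepta-1,5-diene | C=C(C)[C@H](CC=C(C)C)CI | intermediate
8 | 5,7-dihydroxy-2H-chromen-2-one | O=c1ccc2c(O)cc(O)cc2o1 | starting material
9 | (2S,3S)-2,3-dimethyloxirane | C[C@@H]1O[C@H]1C | starting material
10 | 5-hydroxy-7-{[(2R,3S)-3-hydroxybutan-2-yl]oxy}-2H-chromen-2-one | O=c1ccc2c(O)cc(O[C@H](C)[C@H](C)O)cc2o1 | intermediate
11 | 5-hydroxy-7-{[(2R,3S)-3-hydroxybutan-2-yl]oxy}-2-oxo-2H-chromene-6-carbaldehyde | O=c1ccc2c(O)c(C=O)c(O[C@H](C)[C@H](C)O)cc2o1 | intermediate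
12 | 7-{[(2R,3R)-3-bromobutan-2-yl]oxy}-5-hydroxy-2-oxo-2H-chromene-6-carbaldehyde | O=c1ccc2c(O)c(C=O)c(O[C@H](C)[C@@H](C)Br)cc2o1 | intermediate
13 | (7S,8R)-5-hydroxy-7,8-dimethyl-7,8-dihydro-2H,6H-pyrano[3,2-g]chromene-2,6-dione | O=c1ccc2c(O)c3C(=O)[C@@H](C)[C@@H](C)Oc3cc2o1 | intermediate
14 | phenylboronic acid | OB(O)c1ccccc1 | starting material
15 | (4R,7S,8R)-5-hydroxy-7,8-dimethyl-4-phenyl-3,4,7,8-tetrahydro-2H,6H-pyrano[3,2-g]chromene-2,6-dione | O=C1C[C@H](c2ccccc2)c2c(O)c3C(=O)[C@@H](C)[C@@H](C)Oc3cc2O1 | intermediate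
16 | (4R,7S,8R)-10-bromo-5-hydroxy-7,8-dimethyl-4-phenyl-3,4,7,8-tetrahydro-2H,6H-pyrano[3,2-g]chromene-2,6-dione | O=C1C[C@H](c2ccccc2)c2c(O)c3C(=O)[C@@H](C)[C@@H](C)Oc3c(Br)c2O1 | intermediate
17 | [(2S)-5-methyl-2-(prop-1-en-2-yl)hex-4-en-1-yl]zinc iodide | C=C(C)[C@H](CC=C(C)C)C[Zn]I | intermediate
18 | (4R,7S,8R)-5-hydroxy-7,8-dimethyl-10-[(2R)-5-methyl-2-(prop-1-en-2-yl)hex-4-en-1-yl]-4-phenyl-3,4,7,8-tetrahydro-2H,6H-pyrano[3,2-g]chromene-2,6-dione | C=C(C)[C@H](CC=C(C)C)Cc1c2OC(=O)C[C@H](c3ccccc3)c2c(O)c2C(=O)[C@@H](C)[C@@H](C)Oc12 | intermediate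
19 | 3-methylbut-2-en-1-yl acetate | CC(C)=CCOC(C)=O | starting material
20 | (4R,7S,8R,10S)-7,8-dimethyl-10-(3-methylbut-2-en-1-yl)-10-[(2R)-5-methyl-2-(prop-1-en-2-yl)hex-4-en-1-yl]-4-phenyl-3,4,7,8-tetrahydro-2H-pyrano[3,2-g]chromene-2,5,6(10H)-trione | C=C(C)[C@H](CC=C(C)C)C[C@]1(CC=C(C)C)C2=C(C(=O)C3=C1O[C@H](C)[C@H](C)C3=O)[C@@H](c1ccccc1)CC(=O)O2 | intermediate
21 | (3R)-3-{(2R,3S,8S)-5-hydroxy-2,3-dimethyl-8-(3-methylbut-2-en-1-yl)-8-[(2R)-5-methyl-2-(prop-1-en-2-yl)hex-4-en-1-yl]-4,7-dioxo-3,4,7,8-tetrahydro-2H-chromen-6-yl}-3-phenylpropanoic acid (CNP0150579.4) | C=C(C)[C@H](CC=C(C)C)C[C@]1(CC=C(C)C)C(=O)C([C@H](CC(=O)O)c2ccccc2)=C(O)C2=C1O[C@H](C)[C@H](C)C2=O | target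

**Step count**
Total steps: 12. Longest linear sequence: 8 steps (steps 5 to 12, from compound 8); the lavandulyl branch (steps 1 to 4) joins at step 11.

**The three steps most likely to fail, with fallbacks**

Risk 1, the ring closure of step 8. A Breslow intermediate has only been shown to displace primary leaving groups. At this hindered secondary bromide it may eliminate or not react, the free 5-OH may slow carbene addition, and the cis product can epimerise at C7 under base. The fallback sets out from compound 8 and returns at compound 13. Mitsunobu etherification of 8 with (S)-but-3-yn-2-ol (PPh3, diisopropyl azodicarboxylate, inversion) gives 7-{[(2R)-but-3-yn-2-yl]oxy}-5-hydroxy-2H-chromen-2-one F1. Ortho-formylation as in step 6 gives 7-{[(2R)-but-3-yn-2-yl]oxy}-5-hydroxy-2-oxo-2H-chromene-6-carbaldehyde F2. The same thiazolium salt with only catalytic K2CO3 then effects intramolecular hydroacylation of the unactivated alkyne, a reaction known for 2-propargyloxybenzaldehydes, to give (8R)-5-hydroxy-8-methyl-7-methylidene-7,8-dihydro-2H,6H-pyrano[3,2-g]chromene-2,6-dione F3. Hydrogenation of F3 with RhCl(PPh3)3 and H2 from the face opposite the pseudo-axial C8 methyl group gives cis compound 13.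

Risk 2, the dearomative prenylation of step 12. The chelated phenoxide is a weak nucleophile, O-allylation may win, and the sense and level of facial control by the chiral ligand are not established. The fallback sets out from compound 18 and ends at compound 21. Methanolysis of the lactone (K2CO3, MeOH, 0 °C) gives methyl (3R)-3-{(2R,3S)-5,7-dihydroxy-2,3-dimethyl-8-[(2R)-5-methyl-2-(prop-1-en-2-yl)hex-4-en-1-yl]-4-oxo-3,4-dihydro-2H-chromen-6-yl}-3-phenylpropanoate F4. Its dianion is prenylated at C8 with compound 4 under classical acylphloroglucinol conditions (aqueous KOH, 0 °C), and the two C8 epimers, which are diastereomers, are separated by chromatography to give methyl (3R)-3-{(2R,3S,8S)-5-hydroxy-2,3-dimethyl-8-(3-methylbut-2-en-1-yl)-8-[(2R)-5-methyl-2-(prop-1-en-2-yl)hex-4-en-1-yl]-4,7-dioxo-3,4,7,8-tetrahydro-2H-chromen-6-yl}-3-phenylpropanoate F5. Cold LiOH hydrolysis of F5 gives compound 21.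

Risk 3, the conjugate arylation of step 9. The coumarin is electron-rich and carries a peri hydroxyl, so it may be too poor an acceptor for the arylrhodium species. The fallback sets out from compound 13 and returns at compound 15. Oxidative Heck arylation of 13 with compound 14 (Pd(OAc)2, 2,2'-bipyridine, O2) gives (7S,8R)-5-hydroxy-7,8-dimethyl-4-phenyl-7,8-dihydro-2H,6H-pyrano[3,2-g]chromene-2,6-dione F6. Asymmetric conjugate reduction of this 4-phenylcoumarin with a copper hydride catalyst (Cu(OAc)2, (R)-5,5'-bis[di(3,5-di-tert-butyl-4-methoxyphenyl)phosphino]-4,4'-bi-1,3-benzodioxole, diethoxymethylsilane), as used for 4-arylcoumarins on the way to tolterodine, gives compound 15.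

**Further compounds**

F1 | step 8 | 7-{[(2R)-but-3-yn-2-yl]oxy}-5-hydroxy-2H-chromen-2-one | O=c1ccc2c(O)cc(O[C@H](C)C#C)cc2o1
F2 | step 8 | 7-{[(2R)-but-3-yn-2-yl]oxy}-5-hydroxy-2-oxo-2H-chromene-6-carbaldehyde | O=c1ccc2c(O)c(C=O)c(O[C@H](C)C#C)cc2o1
F3 | step 8 | (8R)-5-hydroxy-8-methyl-7-methylidene-7,8-dihydro-2H,6H-pyrano[3,2-g]chromene-2,6-dione | O=c1ccc2c(O)c3C(=O)C(=C)[C@@H](C)Oc3cc2o1
F4 | step 12 | methyl (3R)-3-{(2R,3S)-5,7-dihydroxy-2,3-dimethyl-8-[(2R)-5-methyl-2-(prop-1-en-2-yl)hex-4-en-1-yl]-4-oxo-3,4-dihydro-2H-chromen-6-yl}-3-phenylpropanoate | C=C(C)[C@H](CC=C(C)C)Cc1c(O)c([C@H](CC(=O)OC)c2ccccc2)c(O)c2C(=O)[C@@H](C)[C@@H](C)Oc12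
F5 | step 12 | methyl (3R)-3-{(2R,3S,8S)-5-hydroxy-2,3-dimethyl-8-(3-methylbut-2-en-1-yl)-8-[(2R)-5-methyl-2-(prop-1-en-2-yl)hex-4-en-1-yl]-4,7-dioxo-3,4,7,8-tetrahydro-2H-chromen-6-yl}-3-phenylpropanoate | C=C(C)[C@H](CC=C(C)C)C[C@]1(CC=C(C)C)C(=O)C([C@H](CC(=O)OC)c2ccccc2)=C(O)C2=C1O[C@H](C)[C@H](C)C2=O
F6 | step 9 | (7S,8R)-5-hydroxy-7,8-dimethyl-4-phenyl-7,8-dihydro-2H,6H-pyrano[3,2-g]chromene-2,6-dione | O=c1cc(-c2ccccc2)c2c(O)c3C(=O)[C@@H](C)[C@@H](C)Oc3cc2o1
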